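**Retrosynthetic overview**

1. Target ⇐ its hexa-O-benzyl ether by global hydrogenolysis; ring C of the flavanone is the last ring formed.
2. Ring C ⇐ an (R)-α-aryloxy-α-aryl diazomethyl ketone. A Wolff rearrangement moves C2 from the acyl carbon C4 to the diazomethane carbon C3 (C3–C2 bond, retention), and the ketene carbon C4 then acylates C4a of ring A (C4–C4a bond) in the same flask. The C2–C4 bond of the mandelic-type precursor is absent from the target and is traded for C2–C3.
3. O1–C2 and the C2 stereocentre ⇐ enantioselective palladium-carbene O–H insertion of an α-aryl-α-diazoacetate into 3,5-bis(benzyloxy)phenol; the diazoacetate ⇐ the arylacetate by diazo transfer.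
4. Biaryl C3'–C3''' bond ⇐ Suzuki–Miyaura coupling of a 3'-bromoflavone with an arylacetate boronate; the pyranone ring of the flavone unit is formed first (chalcone condensation, oxidative cyclisation), then the biaryl, then flavanone ring C.
5. Enabling feature: C2 of ring C is a benzylic CH carrying O1 and ring B, joined to C4a through C3–C4, so C2–C3–C4 is the one-carbon homologue of an α-aryloxy-arylacetic acid. C4a of ring A lies ortho to O1 and ortho/para to O5 and O7 (phloroglucinol pattern, both ortho carbons of the aryloxy group equivalent), so it is the carbon that captures the ketene.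

Key step: step 11

Remark on the chemistry: the (2S) configuration of the SMILES is the one made; the precursors up to the diazoketone are (R) only because the CIP priorities of aryl and the carbon chain exchange on homologation, the spatial arrangement staying the same. In the names, Ar = 2',6-bis(benzyloxy)-5'-[5,7-bis(benzyloxy)-4-oxo-4H-chromen-2-yl]-[1,1'-biphenyl]-3-yl.

**Route**

Step 1
Reactants: 1 1-(2,4,6-trihydroxyphenyl)ethan-1-one
Product: 2 1-[2,4-bis(benzyloxy)-6-hydroxyphenyl]ethan-1-one
Conditions: BnBr (2.1 equiv), K2CO3, DMF, rt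
Reagents that add atoms: benzyl bromide BrCc1ccccc1
Why: Williamson ether synthesis; the last ortho hydroxyl is hydrogen-bonded to the acetyl carbonyl and is the least nucleophilic, so two equivalents of benzyl bromide should alkylate the para and one ortho hydroxyl only.

Step 2
Reactants: 2 1-[2,4-bis(benzyloxy)-6-hydroxyphenyl]ethan-1-one; 3 4-(benzyloxy)-3-bromobenzaldehyde
Product: 4 (E)-1-[2,4-bis(benzyloxy)-6-hydroxyphenyl]-3-[4-(benzyloxy)-3-bromophenyl]prop-2-en-1-one
Conditions: KOH (aq.), EtOH/THF, rt; then dil. HCl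
Reagents that add atoms: none
Why: Claisen–Schmidt condensation of a methyl ketone with a non-enolisable aryl aldehyde; the conjugated E-alkene is expected under thermodynamic control.

Step 3
Reactants: 4 (E)-1-[2,4-bis(benzyloxy)-6-hydroxyphenyl]-3-[4-(benzyloxy)-3-bromophenyl]prop-2-en-1-one
Product: 5 5,7-bis(benzyloxy)-2-[4-(benzyloxy)-3-bromophenyl]-4H-chromen-4-one
Conditions: I2 (10 mol %), DMSO, 130 °C
Reagents that add atoms: none
Why: iodine-catalysed oxidative cyclisation of a 2'-hydroxychalcone to a flavone with DMSO as terminal oxidant, a standard flavone synthesis that tolerates aryl bromides and benzyl ethers.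

Step 4
Reactants: 6 methyl 2-(3-bromo-4-hydroxyphenyl)acetate
Product: 7 methyl 2-[4-(benzyloxy)-3-bromophenyl]acetate
Conditions: BnBr, K2CO3, acetone, reflux
Reagents that add atoms: benzyl bromide BrCc1ccccc1
Why: Williamson ether synthesis on a phenol; the carbonate base does not touch the methyl ester.

Step 5
Reactants: 7 methyl 2-[4-(benzyloxy)-3-bromophenyl]acetate
Product: 8 methyl 2-[4-(benzyloxy)-3-(4,4,5,5-tetramethyl-1,3,2-dioxaborolan-2-yl)phenyl]acetate
Conditions: B2pin2, PdCl2(dppf) (3 mol %), KOAc, 1,4-dioxane, 90 °C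
Reagents that add atoms: bis(pinacolato)diboron CC1(C)OB(OC1(C)C)B1OC(C)(C)C(C)(C)O1
Why: Miyaura borylation of an aryl bromide; the acetate base is too weak to enolise or cleave the arylacetate.

Step 6
Reactants: 5 5,7-bis(benzyloxy)-2-[4-(benzyloxy)-3-bromophenyl]-4H-chromen-4-one; 8 methyl 2-[4-(benzyloxy)-3-(4,4,5,5-tetramethyl-1,3,2-dioxaborolan-2-yl)phenyl]acetate
Product: 9 methyl 2-{2',6-bis(benzyloxy)-5'-[5,7-bis(benzyloxy)-4-oxo-4H-chromen-2-yl]-[1,1'-biphenyl]-3-yl}acetate
Conditions: Pd(OAc)2 (5 mol %), SPhos (10 mol %), K3PO4, toluene/H2O, 80 °C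
Reagents that add atoms: none
Why: Suzuki–Miyaura coupling; a biaryl with one ortho benzyloxy group on each ring is within the reach of a dialkylbiarylphosphine catalyst, and the phosphate base should spare the methyl ester.

Step 7
Reactants: 9 methyl 2-{2',6-bis(benzyloxy)-5'-[5,7-bis(benzyloxy)-4-oxo-4H-chromen-2-yl]-[1,1'-biphenyl]-3-yl}acetate
Product: 10 methyl 2-diazo-2-Ar-acetate
Conditions: p-ABSA, DBU, MeCN, 0 °C to rt
Reagents that add atoms: 4-acetamidobenzenesulfonyl azide CC(=O)Nc1ccc(cc1)S(=O)(=O)N=[N+]=[N-]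
Why: Regitz diazo transfer to an arylacetate, whose benzylic ester CH2 is the only position acidic enough for DBU.

Step 8
Reactants: 10 methyl 2-diazo-2-Ar-acetate; 11 3,5-bis(benzyloxy)phenol
Product: 12 methyl (R)-2-Ar-2-[3,5-bis(benzyloxy)phenoxy]acetate
Conditions: PdCl2(PhCN)2 (5 mol %), chiral spirobiindane bis(oxazoline) ligand (6 mol %), NaB[3,5-(CF3)2C6H3]4 (12 mol %), 5 Å MS, CHCl3, 25 °C
Reagents that add atoms: none
Why: enantioselective carbene O–H insertion of an α-aryl-α-diazoacetate into a phenol under a cationic palladium/spiro bis(oxazoline) catalyst, a known reaction for this pair of partner classes; it forms O1–C2 and sets C2, the ligand fixing the face of protonation of the metal-bound enolate, and the ligand antipode that delivers the (R)-ether is to be chosen on a model pair.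

Step 9
Reactants: 12 methyl (R)-2-Ar-2-[3,5-bis(benzyloxy)phenoxy]acetate
Product: 13 (R)-2-Ar-2-[3,5-bis(benzyloxy)phenoxy]acetic acid
Conditions: Me3SnOH, ClCH2CH2Cl, 70 °C; then cold dil. HCl wash
Reagents that add atoms: trimethyltin hydroxide C[Sn](C)(C)O
Why: trimethyltin hydroxide ester cleavage, a near-neutral hydrolysis used for α-epimerisable methyl esters, so the C2–H acidified by aryl, aryloxy and ester is not exposed to free hydroxide or alkoxide.

Step 10
Reactants: 13 (R)-2-Ar-2-[3,5-bis(benzyloxy)phenoxy]acetic acid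
Product: 15 (R)-1-diazo-3-Ar-3-[3,5-bis(benzyloxy)phenoxy]propan-2-one, via acid chloride 14 (not isolated)
Conditions: Me2C=C(Cl)NMe2, CH2Cl2, 0 °C; then added to CH2N2 (3 equiv), Et2O, −10 to 0 °C
Reagents that add atoms: diazomethane C=[N+]=[N-]
Why: acylation of diazomethane by an acid chloride (first stage of the Arndt–Eistert sequence); the chloroenamine makes the chloride without HCl or base, and excess diazomethane rather than an amine takes up the HCl, which should avoid racemisation at C2 through a ketene or enol.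

Step 11
Reactants: 15 (R)-1-diazo-3-Ar-3-[3,5-bis(benzyloxy)phenoxy]propan-2-one
Product: 18 (S)-5,7-bis(benzyloxy)-2-Ar-chroman-4-one, via ketene 16 (not isolated), via acyl trifluoroacetate 17 (not isolated)
Conditions: hν (405–420 nm LEDs), dry CH2Cl2 (0.01 M), −20 °C; then CF3CO2H (2 equiv), −20 to 0 °C, dark
Reagents that add atoms: none
Why: Proposed new method: photolysis of 15 expels N2 with a 1,2-shift of C2 from the acyl carbon C4 to the diazo carbon C3 (Wolff rearrangement), which forms the C3–C2 bond and leaves C4 as the carbonyl carbon of ketene 16; CF3CO2H then adds to the ketene to give the acyl trifluoroacetate 17, whose acyl carbon is attacked by C4a of ring A to form the C4–C4a bond and close ring C. The closest known reaction types are the Arndt–Eistert homologation (Wolff rearrangement with capture of the ketene by a protic nucleophile) and the trifluoroacetic anhydride-mediated cyclisation of 3-aryloxypropanoic acids to chroman-4-ones, which runs through the same kind of mixed anhydride; what is new is the capture of the Wolff ketene by an arene carbon in the same flask. Ring C closes by a 6-exo-trig intramolecular Friedel–Crafts acylation. No stereocentre is created: C2, set in step 8, migrates with retention, and its descriptor changes from R to S only because the CIP priorities of the aryl group and the carbon chain exchange. The step needs the ketene carbon to be taken by C4a rather than by an ortho carbon of ring B (an indan-1-one) or an external nucleophile; this should be secured by the threefold activation of C4a by O1, O5 and O7 against ring B positions that are meta to their only donor, by the equivalence of the two ortho carbons of the 3,5-bis(benzyloxy)phenoxy group, and by dry, dilute, non-nucleophilic conditions. Irradiation above 400 nm addresses the diazoketone and not the flavone chromophore, and the acid is added only after the diazo compound is consumed.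

Step 12
Reactants: 18 (S)-5,7-bis(benzyloxy)-2-Ar-chroman-4-one
Product: 19 (S)-2-[5'-(5,7-dihydroxy-4-oxo-4H-chromen-2-yl)-2',6-dihydroxy-[1,1'-biphenyl]-3-yl]-5,7-dihydroxychroman-4-one
Conditions: H2 (1 atm), 10% Pd/C, THF/MeOH, rt
Reagents that add atoms: none
Why: catalytic hydrogenolysis of six aryl benzyl ethers, a neutral deprotection that should leave the base-sensitive (2S) centre untouched, run at atmospheric pressure and stopped at full conversion to spare the C2–O1 bond and the flavone C2=C3 bond.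

**Compound list**

1 | 1-(2,4,6-trihydroxyphenyl)ethan-1-one | CC(=O)c1c(O)cc(O)cc1O | starting material
2 | 1-[2,4-bis(benzyloxy)-6-hydroxyphenyl]ethan-1-one | CC(=O)c1c(O)cc(OCc2ccccc2)cc1OCc1ccccc1 | intermediate
3 | 4-(benzyloxy)-3-bromobenzaldehyde | O=Cc1ccc(OCc2ccccc2)c(Br)c1 | starting material
4 | (E)-1-[2,4-bis(benzyloxy)-6-hydroxyphenyl]-3-[4-(benzyloxy)-3-bromophenyl]prop-2-en-1-one | O=C(/C=C/c1ccc(OCc2ccccc2)c(Br)c1)c1c(O)cc(OCc2ccccc2)cc1OCc1ccccc1 | intermediate
5 | 5,7-bis(benzyloxy)-2-[4-(benzyloxy)-3-bromophenyl]-4H-chromen-4-one | O=c1cc(-c2ccc(OCc3ccccc3)c(Br)c2)oc2cc(OCc3ccccc3)cc(OCc3ccccc3)c12 | intermediate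
6 | methyl 2-(3-bromo-4-hydroxyphenyl)acetate | COC(=O)Cc1ccc(O)c(Br)c1 | starting material
7 | methyl 2-[4-(benzyloxy)-3-bromophenyl]acetate | COC(=O)Cc1ccc(OCc2ccccc2)c(Br)c1 | intermediate
8 | methyl 2-[4-(benzyloxy)-3-(4,4,5,5-tetramethyl-1,3,2-dioxaborolan-2-yl)phenyl]acetate | COC(=O)Cc1ccc(OCc2ccccc2)c(B2OC(C)(C)C(C)(C)O2)c1 | intermediate
9 | methyl 2-{2',6-bis(benzyloxy)-5'-[5,7-bis(benzyloxy)-4-oxo-4H-chromen-2-yl]-[1,1'-biphenyl]-3-yl}acetate | COC(=O)Cc1ccc(OCc2ccccc2)c(-c2cc(-c3cc(=O)c4c(OCc5ccccc5)cc(OCc5ccccc5)cc4o3)ccc2OCc2ccccc2)c1 | intermediate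
10 | methyl 2-diazo-2-Ar-acetate | COC(=O)C(=[N+]=[N-])c1ccc(OCc2ccccc2)c(-c2cc(-c3cc(=O)c4c(OCc5ccccc5)cc(OCc5ccccc5)cc4o3)ccc2OCc2ccccc2)c1 | intermediate
11 | 3,5-bis(benzyloxy)phenol | Oc1cc(OCc2ccccc2)cc(OCc2ccccc2)c1 | starting material
12 | methyl (R)-2-Ar-2-[3,5-bis(benzyloxy)phenoxy]acetate | COC(=O)[C@@H](c1ccc(OCc2ccccc2)c(-c2cc(-c3cc(=O)c4c(OCc5ccccc5)cc(OCc5ccccc5)cc4o3)ccc2OCc2ccccc2)c1)Oc1cc(OCc2ccccc2)cc(OCc2ccccc2)c1 | intermediate
13 | (R)-2-Ar-2-[3,5-bis(benzyloxy)phenoxy]acetic acid | OC(=O)[C@@H](c1ccc(OCc2ccccc2)c(-c2cc(-c3cc(=O)c4c(OCc5ccccc5)cc(OCc5ccccc5)cc4o3)ccc2OCc2ccccc2)c1)Oc1cc(OCc2ccccc2)cc(OCc2ccccc2)c1 | intermediate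
14 | (R)-2-Ar-2-[3,5-bis(benzyloxy)phenoxy]acetyl chloride | ClC(=O)[C@@H](c1ccc(OCc2ccccc2)c(-c2cc(-c3cc(=O)c4c(OCc5ccccc5)cc(OCc5ccccc5)cc4o3)ccc2OCc2ccccc2)c1)Oc1cc(OCc2ccccc2)cc(OCc2ccccc2)c1 | intermediate
15 | (R)-1-diazo-3-Ar-3-[3,5-bis(benzyloxy)phenoxy]propan-2-one | [N-]=[N+]=CC(=O)[C@@H](c1ccc(OCc2ccccc2)c(-c2cc(-c3cc(=O)c4c(OCc5ccccc5)cc(OCc5ccccc5)cc4o3)ccc2OCc2ccccc2)c1)Oc1cc(OCc2ccccc2)cc(OCc2ccccc2)c1 | intermediate
16 | (S)-3-Ar-3-[3,5-bis(benzyloxy)phenoxy]prop-1-en-1-one (ketene) | O=C=C[C@@H](c1ccc(OCc2ccccc2)c(-c2cc(-c3cc(=O)c4c(OCc5ccccc5)cc(OCc5ccccc5)cc4o3)ccc2OCc2ccccc2)c1)Oc1cc(OCc2ccccc2)cc(OCc2ccccc2)c1 | intermediate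
17 | (S)-3-Ar-3-[3,5-bis(benzyloxy)phenoxy]propanoic trifluoroacetic anhydride | O=C(C[C@@H](c1ccc(OCc2ccccc2)c(-c2cc(-c3cc(=O)c4c(OCc5ccccc5)cc(OCc5ccccc5)cc4o3)ccc2OCc2ccccc2)c1)Oc1cc(OCc2ccccc2)cc(OCc2ccccc2)c1)OC(=O)C(F)(F)F | intermediate
18 | (S)-5,7-bis(benzyloxy)-2-{2',6-bis(benzyloxy)-5'-[5,7-bis(benzyloxy)-4-oxo-4H-chromen-2-yl]-[1,1'-biphenyl]-3-yl}chroman-4-one | O=C1C[C@@H](c2ccc(OCc3ccccc3)c(-c3cc(-c4cc(=O)c5c(OCc6ccccc6)cc(OCc6ccccc6)cc5o4)ccc3OCc3ccccc3)c2)Oc2cc(OCc3ccccc3)cc(OCc3ccccc3)c21 | intermediate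
19 | (S)-2-[5'-(5,7-dihydroxy-4-oxo-4H-chromen-2-yl)-2',6-dihydroxy-[1,1'-biphenyl]-3-yl]-5,7-dihydroxychroman-4-one | O=C1C[C@@H](c2ccc(O)c(-c3cc(-c4cc(=O)c5c(O)cc(O)cc5o4)ccc3O)c2)Oc2cc(O)cc(O)c21 | target

**Count and risks**

Total step count: 12. Longest linear sequence: 10 steps (steps 1, 2, 3, 6, 7, 8, 9, 10, 11, 12).

Steps most likely to fail:

Step 11 (Proposed new method). The ketene may escape the arene and dimerise or be hydrated by traces of water. The excited diazoketone may react as a carbene without rearrangement, for instance by attack on the ortho carbon of the aryloxy ring. Acid-induced ionisation of the p-alkoxybenzylic C2–O1 bond before ring closure may erode the configuration. Fallback, from 15: the Wolff rearrangement is run in the classical Arndt–Eistert way with water as the ketene trap (hν 405–420 nm in THF/H2O, or AgOCOPh in aqueous dioxane without amine) to give (S)-3-Ar-3-[3,5-bis(benzyloxy)phenoxy]propanoic acid F1. This acid is then closed with trifluoroacetic anhydride in CH2Cl2 at 0 °C, the established mixed-anhydride Friedel–Crafts cyclisation of 3-aryloxypropanoic acids to chroman-4-ones, which passes through 17 and comes back to the route at 18.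

Step 8. The large, Lewis-basic diazo ester may give poor facial control in the proton transfer, or the carbene may attack a ring carbon of the very electron-rich phenol instead of its O–H bond. Fallback, from 10: oxidation of the diazo group with dimethyldioxirane in acetone should give the keto ester methyl 2-Ar-2-oxoacetate F2. Asymmetric transfer hydrogenation with RuCl[(R,R)-TsDPEN](p-cymene) and HCO2H/Et3N (the catalyst antipode expected, by the aryl ketone model, to give the (S)-alcohol) should give methyl (S)-2-Ar-2-hydroxyacetate F3. Mitsunobu etherification of F3 with phenol 11 (PPh3, DIAD, toluene, 0 °C) proceeds with inversion and comes back to the route at 12.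

Step 10. The acid chloride may lose its configuration at C2 by enolisation or ketene formation, and HCl may add to the diazoketone to give a chloromethyl ketone. Fallback, from 13: activation as the mixed carbonic anhydride (R)-2-Ar-2-[3,5-bis(benzyloxy)phenoxy]acetic isobutyl carbonic anhydride F4 (isobutyl chloroformate, N-methylmorpholine, THF, −20 °C) and treatment with ethereal CH2N2 at −20 to 0 °C. This is the activation mode used for racemisation-prone arylglycine derivatives and generates no acyl halide and no HCl; it comes back to the route at 15.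

**Further compounds**

F1 | step 11 | (S)-3-Ar-3-[3,5-bis(benzyloxy)phenoxy]propanoic acid | OC(=O)C[C@@H](c1ccc(OCc2ccccc2)c(-c2cc(-c3cc(=O)c4c(OCc5ccccc5)cc(OCc5ccccc5)cc4o3)ccc2OCc2ccccc2)c1)Oc1cc(OCc2ccccc2)cc(OCc2ccccc2)c1
F2 | step 8 | methyl 2-Ar-2-oxoacetate | COC(=O)C(=O)c1ccc(OCc2ccccc2)c(-c2cc(-c3cc(=O)c4c(OCc5ccccc5)cc(OCc5ccccc5)cc4o3)ccc2OCc2ccccc2)c1
F3 | step 8 | methyl (S)-2-Ar-2-hydroxyacetate | COC(=O)[C@H](c1ccc(OCc2ccccc2)c(-c2cc(-c3cc(=O)c4c(OCc5ccccc5)cc(OCc5ccccc5)cc4o3)ccc2OCc2ccccc2)c1)O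
F4 | step 10 | (R)-2-Ar-2-[3,5-bis(benzyloxy)phenoxy]acetic isobutyl carbonic anhydride | CC(C)COC(=O)OC(=O)[C@@H](c1ccc(OCc2ccccc2)c(-c2cc(-c3cc(=O)c4c(OCc5ccccc5)cc(OCc5ccccc5)cc4o3)ccc2OCc2ccccc2)c1)Oc1cc(OCc2ccccc2)cc(OCc2ccccc2)c1
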